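Remark (numbering): germacrane numbering is used. C1=C10 carries the methyl C14, C4=C5 carries the acyloxymethyl carbon C15, C6 carries the free OH, C7 carries the acrylate carbons C11–C13, and C8 carries the lactone oxygen. The SMILES reads as 6R,7S,8S with a trans-fused lactone and both ring olefins ring-trans (1(10)E; 4Z by CIP because of the C15 oxygen).

## The problem

The target is a ten-membered carbocycle (C1–C10) with two ring-trans trisubstituted olefins, C1=C10 and C4=C5, forming an E,E-cyclodeca-1,5-diene, trans-fused at C7–C8 to an α-methylene-γ-butyrolactone (C11, C12, C13, O on C8). Closing this strained ring is the hardest task: the olefin geometries cannot be corrected once they are in the ring, so both must be set on open-chain pieces. The three stereocentres C6 (OH), C7 and C8 (O) are contiguous and syn,syn in the zigzag projection. C7 is the hub: C8 can control C7 through the five-membered lactone, and C7 can control C6 through a cyclic transition state. The feature that makes the key step possible is the unit C13–C11–C7: C7 is both a ring atom of the lactone and the terminus of a 2-carboxyallyl system, and the neighbouring C6 is a carbinol. C6(OH)–C7–C11=C13 is therefore a homoallylic alcohol, and the lactone written as a 3-(bromomethyl)furan-2(5H)-one (C7=C11, Br on C13) is an allyl nucleophile whose geometry is locked by the ring. O6 and O8 are both γ to C12, so the 8,12-lactone with free 6-OH must be secured, and the primary C15–OH must be acylated beside the secondary 6-OH. Sensitive groups are the α-methylene lactone (Michael acceptor), the germacradiene (Cope rearrangement on heating, transannular cyclisation in acid), the allylic acetate of the side chain (SN2′, Pd(0)), the γ-H of the butenolide precursors (base) and a (Z)-enal.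

## Retrosynthesis

**C15–O ester (35 ⇒ 28 + 34).** The ester bond between O15 and the side-chain carbonyl is cut first. The side chain is an enoate with an allylic acetate and would not survive organometallic, Pd(0) or Cr(II) steps, so it goes on last. The diol 28 has very different hydroxyls (primary allylic C15–OH against secondary C6–OH flanked by C7), so the forward step only has to be a mild, chemoselective acylation. Acid 34 comes from 29 and 30 by a Morita–Baylis–Hillman reaction and acetate transposition (31, 33).

**C6–C7 bond (28 ⇒ 27 ⇒ 25), the key cut.** After removing the C15 silyl ether (27), the C6–C7 bond is cut; the double bond moves into the lactone (C7=C11) and bromine goes on C13, giving the enal–bromomethylbutenolide 25 (reacting through allylchromium 26). Against the neighbouring C7–C8 cut, this one leaves the lactone intact, so the 8,12-regiochemistry is settled beforehand, only one stereocentre is needed in the precursor, and the aldehyde is a conjugated enal. Cuts in the diene half (C1–C2, C2–C3) create no stereocentre and would carry the lactone through a coupling macrocyclisation. The precursor is monocyclic with one stereocentre; the product is bicyclic with three. The forward reaction must close the ring rather than oligomerise, attack through C7, and relay C8 → C7 → C6.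

**Butenolide ring (25 ⇒ 24 ⇒ 23 ⇒ 22 ⇒ 20 + 21).** The C7=C11 double bond (ring-closing metathesis) and the O8–C12 ester bond are cut. This takes C11, C12 and C13 from commercial acid 21 and reduces the problem to the secondary allylic alcohol 20. The C6 aldehyde is carried as a TBS ether through coupling and metathesis and released late (23 → 24 → 25). The forward steps must spare the allylic bromide and use no base once the butenolide C8–H exists.

**C1–C2 bond (20 ⇒ 8 + 17).** This sp2–sp3 cut divides the chain into two pieces of similar size, each with one trisubstituted olefin that can be made by syn-addition to an alkyne. A C2–C3 cut would be an allyl–allyl coupling with regiochemical ambiguity, and olefination at C1=C10 or C4=C5 would not be stereocontrolled. The forward reaction is a B-alkyl Suzuki–Miyaura coupling with retention at the alkenyl iodide.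

**Fragment 17 (⇒ 15 ⇒ 14 ⇒ 12 ⇒ 9 + 10).** The C10–C14 and C1–I bonds are cut by carboalumination of alkyne 15, which fixes the E geometry. The terminal vinyl carbon comes from a sulfonium ylide acting on epoxide 13, and C9–C10 from alkynylation of (S)-epichlorohydrin 9 with 10 (via 11). C7, C8, C9 and the only stereocentre of the route come from 9.

**Fragment 8 (⇒ 7 ⇒ 4 + 5; 4 ⇒ 3 ⇒ 2 ⇒ 1).** The C3–C4 bond is cut (alkenyllithium 6 plus oxirane 5 supplies C2 and C3), then H and Sn are removed across C4=C5. Syn-hydrostannation of the symmetrical diol 1 places C15 and C6 cis, which is the ring-trans geometry. The bulk of tin differentiates the two hydroxyls (2 → 3 → 4).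

## Roads not taken

**Alternative 1:** the most obvious route, "lactone last". The C7–C8 bond and the lactone C12–O8 bond are cut. The open-chain ω-formyl (Z)-2-(bromomethyl)enoate A1, with C6 as a silyl ether, would be closed with Cr(II) (Nozaki–Hiyama–Kishi) and the C8 alkoxide would lactonise to A2. The chosen plan is better for four reasons:
- A1 needs a second stereocentre-forming step for C6 and a Morita–Baylis–Hillman/bromination sequence on an α-oxygenated aldehyde.
- The C8 aldehyde of A1 is β,γ-unsaturated and prone to conjugation.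
- The acyclic allylchromium of A1 can equilibrate its geometry, so C7 and C8 would both be set against C6 with no rigid element.
- A2 still needs C6 deprotection.

In 25 the allyl geometry is locked by the ring, one stereocentre does the work, and 6-OH is delivered free.

**Alternative 2:** the C6–C7 bond is cut but O6 is reconnected to C13. The 13-membered diallyl ether A3 would undergo [2,3]-Wittig ring contraction to carbocycle A4. The ring would close by easy etherification and the sigmatropic step would form C6–C7 and the exocyclic methylene together. The chosen plan is better for three reasons: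
- A3 has several allylic α-oxy CH2 groups (C6, C13, C12, C15) competing for deprotonation under strong base.
- A4 still needs C12 raised to the acid level while 6-OH and 8-OH, both γ to C12, compete for lactonisation.
- A3 is most easily made by reducing a butenolide of type 23, so the route would be at least five steps longer.

**Alternative 3:** the C8–C9 bond is cut and C1 is reconnected to C6. Anionic oxy-Cope rearrangement of the 1,2-dialkenylcyclohexenol A5 would give the cyclodecadienone A6 with C1=C10 E. The chosen plan is better for three reasons: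
- C4=C5 lies in the cyclohexene of A5 and reaches A6 ring-cis, the wrong geometry for this target.
- C6 arrives as a ketone and C7, C8 as unfunctionalised carbons.
- All three stereocentres and the lactone would have to be installed afterwards on a flexible medium ring.

Key step: step 15

## Route

Step 1
Reactants: 1 2-butyne-1,4-diol
Product: 2 (E)-2-(tributylstannyl)but-2-ene-1,4-diol
Conditions: Bu3SnH, PdCl2(PPh3)2 (2 mol %), THF, 0 °C to rt
Reagents that add atoms: tributyltin hydride, CCCC[SnH](CCCC)CCCC
Why: Pd-catalysed syn-hydrostannation of a symmetrical alkyne (no regiochemical issue); H and Sn add cis, so the two CH2O groups (future C15 and C6) end up cis, the ring-trans C4=C5 geometry once tin is replaced with retention.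

Step 2
Reactants: 2 (E)-2-(tributylstannyl)but-2-ene-1,4-diol
Product: 3 (E)-4-[(tert-butyldimethylsilyl)oxy]-2-(tributylstannyl)but-2-en-1-ol
Conditions: TBSCl (1.0 equiv), imidazole, CH2Cl2, −20 to 0 °C
Reagents that add atoms: tert-butyldimethylsilyl chloride, CC(C)(C)[Si](C)(C)Cl
Why: Kinetic monosilylation of the less hindered hydroxyl (on the CH= carbon, future C6); the other hydroxyl is shielded by the geminal Bu3Sn group.

Step 3
Reactants: 3 (E)-4-[(tert-butyldimethylsilyl)oxy]-2-(tributylstannyl)but-2-en-1-ol
Product: 4 (E)-4-[(tert-butyldimethylsilyl)oxy]-1-[(tert-butyldiphenylsilyl)oxy]-2-(tributylstannyl)but-2-ene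
Conditions: TBDPSCl, imidazole, DMAP (cat.), DMF, rt
Reagents that add atoms: tert-butyldiphenylsilyl chloride, CC(C)(C)[Si](Cl)(c1ccccc1)c1ccccc1
Why: Silylation of the remaining (future C15) hydroxyl with an acid-stable group, so that the C6 TBS ether can later be removed selectively.

Step 4
Reactants: 4 (E)-4-[(tert-butyldimethylsilyl)oxy]-1-[(tert-butyldiphenylsilyl)oxy]-2-(tributylstannyl)but-2-ene; 5 ethylene oxide
Product: 7 (Z)-5-[(tert-butyldimethylsilyl)oxy]-3-{[(tert-butyldiphenylsilyl)oxy]methyl}pent-3-en-1-ol, via alkenyllithium 6 (not isolated)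
Conditions: n-BuLi, THF, −78 °C; then ethylene oxide, BF3·OEt2, −78 °C
Reagents that add atoms: none
Why: Tin–lithium exchange with retention of olefin geometry, then BF3-promoted opening of oxirane by the alkenyllithium; C3 and C2 are attached trans to C6, and the low temperature suppresses β-elimination of the silyloxide.

Step 5
Reactants: 7 (Z)-5-[(tert-butyldimethylsilyl)oxy]-3-{[(tert-butyldiphenylsilyl)oxy]methyl}pent-3-en-1-ol
Product: 8 (Z)-1-[(tert-butyldimethylsilyl)oxy]-3-{[(tert-butyldiphenylsilyl)oxy]methyl}-5-iodopent-2-ene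
Conditions: I2, PPh3, imidazole, CH2Cl2, 0 °C
Reagents that add atoms: iodine, II
Why: Appel iodination of the primary homoallylic alcohol under neutral conditions; silyl ethers and olefin are unaffected.

Step 6
Reactants: 9 (S)-epichlorohydrin; 10 ethynyltrimethylsilane
Product: 12 (S)-1-chloro-5-(trimethylsilyl)pent-4-yn-2-ol, via lithium acetylide 11 (not isolated)
Conditions: n-BuLi, THF, −78 °C; then BF3·OEt2 and 9, −78 °C
Reagents that add atoms: none
Why: BF3-promoted alkynylation at the unsubstituted epoxide carbon (SN2); no bond to the stereocentre is broken, so it becomes C8 with S configuration.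

Step 7
Reactants: 12 (S)-1-chloro-5-(trimethylsilyl)pent-4-yn-2-ol
Product: 14 (S)-6-(trimethylsilyl)hex-1-en-5-yn-3-ol, via epoxide 13 (not isolated)
Conditions: Me3S+ I− (4 equiv), n-BuLi (3.9 equiv), THF, −10 °C to rt
Reagents that add atoms: trimethylsulfonium iodide, C[S+](C)C.[I-]
Why: The alkoxide closes to terminal epoxide 13; dimethylsulfonium methylide opens it and a second equivalent induces loss of Me2S, giving the one-carbon-homologated allylic alcohol (sulfonium ylide epoxide-to-allylic-alcohol homologation). The C–O bond of the stereocentre is never broken.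

Step 8
Reactants: 14 (S)-6-(trimethylsilyl)hex-1-en-5-yn-3-ol
Product: 15 (S)-hex-1-en-5-yn-3-ol
Conditions: K2CO3, MeOH, rt
Reagents that add atoms: none
Why: Methanolysis of the alkynyl C–Si bond frees the terminal alkyne needed for carbometalation.

Step 9
Reactants: 15 (S)-hex-1-en-5-yn-3-ol
Product: 17 (S,E)-6-iodo-5-methylhexa-1,5-dien-3-ol, via alkenylalane 16 (not isolated)
Conditions: Me3Al (3 equiv), Cp2ZrCl2 (25 mol %), CH2Cl2, 0 °C to rt; then I2, THF, −30 °C
Reagents that add atoms: trimethylaluminium, C[Al](C)C; iodine, II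
Why: Negishi Zr-catalysed carboalumination adds Me (C14) and Al syn, Me to the internal carbon, and iodinolysis proceeds with retention; this sets the E geometry of C1=C10. The monosubstituted alkene is much less reactive than the alkyne.

Step 10
Reactants: 8 (Z)-1-[(tert-butyldimethylsilyl)oxy]-3-{[(tert-butyldiphenylsilyl)oxy]methyl}-5-iodopent-2-ene; 17 (S,E)-6-iodo-5-methylhexa-1,5-dien-3-ol
Product: 20 (3S,5E,9Z)-11-[(tert-butyldimethylsilyl)oxy]-9-{[(tert-butyldiphenylsilyl)oxy]methyl}-5-methylundeca-1,5,9-trien-3-ol, via alkyllithium 18 (not isolated), via borate 19 (not isolated)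
Conditions: 8, t-BuLi (2.1 equiv), Et2O, −78 °C; B-methoxy-9-BBN, THF, −78 °C to rt; then 17, PdCl2(dppf) (5 mol %), AsPh3, Cs2CO3, DMF/H2O, rt
Reagents that add atoms: none
Why: B-alkyl Suzuki–Miyaura coupling through the lithium alkyl(methoxy)borate made by iodine–lithium exchange; it forms C1–C2 with retention at the alkenyl iodide and tolerates the free hydroxyl and both silyl ethers.

Step 11
Reactants: 20 (3S,5E,9Z)-11-[(tert-butyldimethylsilyl)oxy]-9-{[(tert-butyldiphenylsilyl)oxy]methyl}-5-methylundeca-1,5,9-trien-3-ol; 21 2-(bromomethyl)acrylic acid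
Product: 22 (3S,5E,9Z)-11-[(tert-butyldimethylsilyl)oxy]-9-{[(tert-butyldiphenylsilyl)oxy]methyl}-5-methylundeca-1,5,9-trien-3-yl 2-(bromomethyl)acrylate
Conditions: DCC, DMAP (5 mol %), CH2Cl2, 0 °C
Reagents that add atoms: none
Why: Steglich esterification of the secondary allylic alcohol; low temperature and only catalytic DMAP limit SN2′ attack on the allylic bromide, and the stereocentre is untouched.

Step 12
Reactants: 22 (3S,5E,9Z)-11-[(tert-butyldimethylsilyl)oxy]-9-{[(tert-butyldiphenylsilyl)oxy]methyl}-5-methylundeca-1,5,9-trien-3-yl 2-(bromomethyl)acrylate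
Product: 23 (S)-3-(bromomethyl)-5-[(2E,6Z)-8-[(tert-butyldimethylsilyl)oxy]-6-{[(tert-butyldiphenylsilyl)oxy]methyl}-2-methylocta-2,6-dien-1-yl]furan-2(5H)-one
Conditions: Hoveyda–Grubbs II (10 mol %), toluene (5 mM), 80 °C
Reagents that add atoms: none
Why: Ring-closing metathesis: the Ru carbene forms at the monosubstituted vinyl group and closes onto the 1,1-disubstituted acrylate to give the five-membered butenolide (C7=C11) with loss of ethene; the trisubstituted chain olefins are inert.

Step 13
Reactants: 23 (S)-3-(bromomethyl)-5-[(2E,6Z)-8-[(tert-butyldimethylsilyl)oxy]-6-{[(tert-butyldiphenylsilyl)oxy]methyl}-2-methylocta-2,6-dien-1-yl]furan-2(5H)-one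
Product: 24 (S)-3-(bromomethyl)-5-[(2E,6Z)-6-{[(tert-butyldiphenylsilyl)oxy]methyl}-8-hydroxy-2-methylocta-2,6-dien-1-yl]furan-2(5H)-one
Conditions: PPTS (0.2 equiv), MeOH/CH2Cl2, rt
Reagents that add atoms: none
Why: Acid-catalysed methanolysis removes the primary TBS ether much faster than the primary TBDPS ether; no base is present, so the butenolide C8–H and the allylic bromide are not endangered.

Step 14
Reactants: 24 (S)-3-(bromomethyl)-5-[(2E,6Z)-6-{[(tert-butyldiphenylsilyl)oxy]methyl}-8-hydroxy-2-methylocta-2,6-dien-1-yl]furan-2(5H)-one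
Product: 25 (2Z,6E)-8-[(S)-4-(bromomethyl)-5-oxo-2,5-dihydrofuran-2-yl]-3-{[(tert-butyldiphenylsilyl)oxy]methyl}-7-methylocta-2,6-dienal
Conditions: activated MnO2 (15 equiv), CH2Cl2, rt
Reagents that add atoms: none
Why: MnO2 oxidises only the allylic alcohol, under neutral heterogeneous conditions that should not isomerise the (Z)-enal or touch the bromide.

Step 15
Reactants: 25 (2Z,6E)-8-[(S)-4-(bromomethyl)-5-oxo-2,5-dihydrofuran-2-yl]-3-{[(tert-butyldiphenylsilyl)oxy]methyl}-7-methylocta-2,6-dienal
Product: 27 (3aS,4R,5Z,9E,11aS)-6-{[(tert-butyldiphenylsilyl)oxy]methyl}-4-hydroxy-10-methyl-3-methylidene-3a,4,7,8,11,11a-hexahydrocyclodeca[b]furan-2(3H)-one (6R,7S,8S in germacrane numbering), via allylchromium 26 (not isolated)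
Conditions: CrCl2 (10 equiv), THF, rt, 25 added over 12 h (final 2 mM)
Reagents that add atoms: none
Why: CrCl2 reduces the allylic C13–Br bond to the allylchromium(III) species 26 (Cr on the exocyclic C13), which adds through its γ-carbon C7 to the C6 aldehyde in a six-membered chair transition state and moves the double bond to C11=C13 (intramolecular Nozaki–Hiyama–Kishi allylation). The closest known reaction types are the Cr(II)-mediated closure of ten-membered germacranolide rings from ω-formyl 2-(bromomethyl)acrylates and the intermolecular Barbier addition of 3-(bromomethyl)furan-2(5H)-ones to aldehydes. The ten-membered carbocycle closes by 10-exo-trig attack of C7 on the aldehyde carbon (C6–C7 bond), with the lactone already in place. C7 is controlled by C8: the five-membered lactone can bridge C7 and C8 of the developing crown-like ring only when C6 and C9 leave it on opposite faces, so the new bond should form trans to C9 (7S from 8S). C6 is controlled by the allyl geometry, which the lactone ring fixes (C8 trans to C13, an E-crotyl-type reagent): with the alkenyl residue of the aldehyde pseudo-equatorial, the chair should give the anti homoallylic alcohol, that is 6R. The step needs 1,2- rather than 1,4-addition to the enal (normal for allylchromium reagents), ring closure rather than oligomerisation (slow addition, high dilution), and retention of the (Z)-enal and the 8,12-lactone (neutral, room temperature, no base). Both ring olefins are already correct in 25, so only one sp3–sp3 bond has to be made in the strained ring.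

Step 16
Reactants: 27 (3aS,4R,5Z,9E,11aS)-6-{[(tert-butyldiphenylsilyl)oxy]methyl}-4-hydroxy-10-methyl-3-methylidene-3a,4,7,8,11,11a-hexahydrocyclodeca[b]furan-2(3H)-one
Product: 28 (3aS,4R,5Z,9E,11aS)-4-hydroxy-6-(hydroxymethyl)-10-methyl-3-methylidene-3a,4,7,8,11,11a-hexahydrocyclodeca[b]furan-2(3H)-one
Conditions: TBAF, AcOH (1:1), THF, 0 °C
Reagents that add atoms: none
Why: Fluoride cleavage of the primary silyl ether; acetic acid buffers the medium so that neither Michael addition to the α-methylene lactone nor O8-to-O6 lactone migration is promoted, and the low temperature avoids Cope rearrangement.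

Step 17
Reactants: 29 tert-butyl acrylate; 30 acetaldehyde
Product: 31 tert-butyl 3-hydroxy-2-methylenebutanoate (racemic)
Conditions: DABCO (0.3 equiv), dioxane/H2O, rt
Reagents that add atoms: none
Why: Morita–Baylis–Hillman reaction; the carbinol stereocentre is lost in the next step, so the racemate suffices.

Step 18
Reactants: 31 tert-butyl 3-hydroxy-2-methylenebutanoate
Product: 33 tert-butyl (E)-2-(acetoxymethyl)but-2-enoate, via acetate 32 (not isolated)
Conditions: Ac2O, Et3N, DMAP (cat.), CH2Cl2, 0 °C; then DABCO (1 equiv), THF, 60 °C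
Reagents that add atoms: acetic anhydride, CC(=O)OC(C)=O
Why: Acetylation, then DABCO-mediated SN2′–SN2′ transposition of the Morita–Baylis–Hillman acetate to the more stable trisubstituted enoate; thermodynamic control should favour the E isomer (methyl trans to the ester, as in tiglates).

Step 19
Reactants: 33 tert-butyl (E)-2-(acetoxymethyl)but-2-enoate
Product: 34 (E)-2-(acetoxymethyl)but-2-enoic acid
Conditions: TFA, CH2Cl2, 0 °C to rt
Reagents that add atoms: none
Why: Acidolysis of the tert-butyl ester (loss of isobutene) leaves the acetate and the olefin geometry untouched.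

Step 20
Reactants: 28 (3aS,4R,5Z,9E,11aS)-4-hydroxy-6-(hydroxymethyl)-10-methyl-3-methylidene-3a,4,7,8,11,11a-hexahydrocyclodeca[b]furan-2(3H)-one; 34 (E)-2-(acetoxymethyl)but-2-enoic acid
Product: 35 CNP0184624.1, [(3aS,4R,5Z,9E,11aS)-4-hydroxy-10-methyl-3-methylidene-2-oxo-2,3,3a,4,7,8,11,11a-octahydrocyclodeca[b]furan-6-yl]methyl (E)-2-(acetoxymethyl)but-2-enoate
Conditions: EDC·HCl (1.2 equiv), DMAP (10 mol %), 34 (1.1 equiv), CH2Cl2, −20 to 0 °C
Reagents that add atoms: none
Why: Carbodiimide (Steglich-type) esterification at low temperature should discriminate the unhindered primary allylic C15–OH from the secondary C6–OH flanked by C7; no stereocentre is affected.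

## Compound list

1 | 2-butyne-1,4-diol | OCC#CCO | starting material
2 | (E)-2-(tributylstannyl)but-2-ene-1,4-diol | OC/C=C(CO)/[Sn](CCCC)(CCCC)CCCC | intermediate
3 | (E)-4-[(tert-butyldimethylsilyl)oxy]-2-(tributylstannyl)but-2-en-1-ol | CC(C)(C)[Si](C)(C)OC/C=C(CO)/[Sn](CCCC)(CCCC)CCCC | intermediate
4 | (E)-4-[(tert-butyldimethylsilyl)oxy]-1-[(tert-butyldiphenylsilyl)oxy]-2-(tributylstannyl)but-2-ene | CC(C)(C)[Si](C)(C)OC/C=C(CO[Si](c1ccccc1)(c1ccccc1)C(C)(C)C)/[Sn](CCCC)(CCCC)CCCC | intermediate
5 | ethylene oxide | C1CO1 | starting material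
6 | (Z)-{4-[(tert-butyldimethylsilyl)oxy]-1-[(tert-butyldiphenylsilyl)oxy]but-2-en-2-yl}lithium | [Li]/C(CO[Si](c1ccccc1)(c1ccccc1)C(C)(C)C)=C/CO[Si](C)(C)C(C)(C)C | intermediate
7 | (Z)-5-[(tert-butyldimethylsilyl)oxy]-3-{[(tert-butyldiphenylsilyl)oxy]methyl}pent-3-en-1-ol | OCC/C(CO[Si](c1ccccc1)(c1ccccc1)C(C)(C)C)=C/CO[Si](C)(C)C(C)(C)C | intermediate
8 | (Z)-1-[(tert-butyldimethylsilyl)oxy]-3-{[(tert-butyldiphenylsilyl)oxy]methyl}-5-iodopent-2-ene | ICC/C(CO[Si](c1ccccc1)(c1ccccc1)C(C)(C)C)=C/CO[Si](C)(C)C(C)(C)C | intermediate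
9 | (S)-epichlorohydrin | ClC[C@@H]1CO1 | starting material
10 | ethynyltrimethylsilane | C#C[Si](C)(C)C | starting material
11 | lithium (trimethylsilyl)acetylide | [Li]C#C[Si](C)(C)C | intermediate
12 | (S)-1-chloro-5-(trimethylsilyl)pent-4-yn-2-ol | ClC[C@@H](O)CC#C[Si](C)(C)C | intermediate
13 | (S)-2-[3-(trimethylsilyl)prop-2-yn-1-yl]oxirane | C[Si](C)(C)C#CC[C@H]1CO1 | intermediate
14 | (S)-6-(trimethylsilyl)hex-1-en-5-yn-3-ol | C=C[C@@H](O)CC#C[Si](C)(C)C | intermediate
15 | (S)-hex-1-en-5-yn-3-ol | C=C[C@@H](O)CC#C | intermediate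
16 | dimethylaluminium alkoxide of (S,E)-6-(dimethylalumanyl)-5-methylhexa-1,5-dien-3-ol | C=C[C@@H](O[Al](C)C)C/C(C)=C/[Al](C)C | intermediate
17 | (S,E)-6-iodo-5-methylhexa-1,5-dien-3-ol | C=C[C@@H](O)C/C(C)=C/I | intermediate
18 | (Z)-{5-[(tert-butyldimethylsilyl)oxy]-3-{[(tert-butyldiphenylsilyl)oxy]methyl}pent-3-en-1-yl}lithium | [Li]CC/C(CO[Si](c1ccccc1)(c1ccccc1)C(C)(C)C)=C/CO[Si](C)(C)C(C)(C)C | intermediate
19 | lithium B-alkyl-B-methoxy-9-borabicyclo[3.3.1]nonanate derived from 18 | [Li+].CO[B-]1(CC/C(CO[Si](c2ccccc2)(c2ccccc2)C(C)(C)C)=C/CO[Si](C)(C)C(C)(C)C)C2CCCC1CCC2 | intermediate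
20 | (3S,5E,9Z)-11-[(tert-butyldimethylsilyl)oxy]-9-{[(tert-butyldiphenylsilyl)oxy]methyl}-5-methylundeca-1,5,9-trien-3-ol | C=C[C@@H](O)C/C(C)=C/CC/C(CO[Si](c1ccccc1)(c1ccccc1)C(C)(C)C)=C/CO[Si](C)(C)C(C)(C)C | intermediate
21 | 2-(bromomethyl)acrylic acid | OC(=O)C(=C)CBr | starting material
22 | (3S,5E,9Z)-11-[(tert-butyldimethylsilyl)oxy]-9-{[(tert-butyldiphenylsilyl)oxy]methyl}-5-methylundeca-1,5,9-trien-3-yl 2-(bromomethyl)acrylate | C=C[C@@H](OC(=O)C(=C)CBr)C/C(C)=C/CC/C(CO[Si](c1ccccc1)(c1ccccc1)C(C)(C)C)=C/CO[Si](C)(C)C(C)(C)C | intermediate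
23 | (S)-3-(bromomethyl)-5-[(2E,6Z)-8-[(tert-butyldimethylsilyl)oxy]-6-{[(tert-butyldiphenylsilyl)oxy]methyl}-2-methylocta-2,6-dien-1-yl]furan-2(5H)-one | BrCC1=C[C@H](C/C(C)=C/CC/C(CO[Si](c2ccccc2)(c2ccccc2)C(C)(C)C)=C/CO[Si](C)(C)C(C)(C)C)OC1=O | intermediate
24 | (S)-3-(bromomethyl)-5-[(2E,6Z)-6-{[(tert-butyldiphenylsilyl)oxy]methyl}-8-hydroxy-2-methylocta-2,6-dien-1-yl]furan-2(5H)-one | BrCC1=C[C@H](C/C(C)=C/CC/C(CO[Si](c2ccccc2)(c2ccccc2)C(C)(C)C)=C/CO)OC1=O | intermediate
25 | (2Z,6E)-8-[(S)-4-(bromomethyl)-5-oxo-2,5-dihydrofuran-2-yl]-3-{[(tert-butyldiphenylsilyl)oxy]methyl}-7-methylocta-2,6-dienal | BrCC1=C[C@H](C/C(C)=C/CC/C(CO[Si](c2ccccc2)(c2ccccc2)C(C)(C)C)=C/C=O)OC1=O | intermediate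
26 | allylchromium(III) dichloride derived from 25 (Cr on C13) | Cl[Cr](Cl)CC1=C[C@H](C/C(C)=C/CC/C(CO[Si](c2ccccc2)(c2ccccc2)C(C)(C)C)=C/C=O)OC1=O | intermediate
27 | (3aS,4R,5Z,9E,11aS)-6-{[(tert-butyldiphenylsilyl)oxy]methyl}-4-hydroxy-10-methyl-3-methylidene-3a,4,7,8,11,11a-hexahydrocyclodeca[b]furan-2(3H)-one | C=C1C(=O)O[C@H]2C/C(C)=C/CC/C(CO[Si](c3ccccc3)(c3ccccc3)C(C)(C)C)=C/[C@@H](O)[C@H]12 | intermediate
28 | (3aS,4R,5Z,9E,11aS)-4-hydroxy-6-(hydroxymethyl)-10-methyl-3-methylidene-3a,4,7,8,11,11a-hexahydrocyclodeca[b]furan-2(3H)-one | C=C1C(=O)O[C@H]2C/C(C)=C/CC/C(CO)=C/[C@@H](O)[C@H]12 | intermediate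
29 | tert-butyl acrylate | C=CC(=O)OC(C)(C)C | starting material
30 | acetaldehyde | CC=O | starting material
31 | tert-butyl 3-hydroxy-2-methylenebutanoate (racemic) | CC(O)C(=C)C(=O)OC(C)(C)C | intermediate
32 | tert-butyl 3-acetoxy-2-methylenebutanoate (racemic) | CC(OC(C)=O)C(=C)C(=O)OC(C)(C)C | intermediate
33 | tert-butyl (E)-2-(acetoxymethyl)but-2-enoate | CC(C)(C)OC(=O)/C(=C/C)COC(C)=O | intermediate
34 | (E)-2-(acetoxymethyl)but-2-enoic acid | OC(=O)/C(=C/C)COC(C)=O | intermediate
35 | CNP0184624.1 | C=C1C(=O)O[C@H]2C/C(C)=C/CC/C(COC(=O)/C(=C/C)COC(C)=O)=C/[C@@H](O)[C@H]12 | target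

## Step count and least certain steps

Total step count: 20. Longest linear sequence: 13 steps (1–5, 10–16, 20, from 2-butyne-1,4-diol).

**Step 15 (key step).** The ring closure may be outrun by intermolecular coupling or by protonation of the allylchromium, and the aldehyde face may be selected poorly, because the tether could also allow a boat-like arrangement that leads to the C6 epimer. The chromium alkoxide could also start acyl migration from O8 to O6. Fallback: the cyclisation is run on 25 as planned and the C6 stereochemistry is corrected afterwards by reagent control. The C6-epimeric alcohol F1, alone or mixed with 27, is oxidised with Dess–Martin periodinane (NaHCO3, CH2Cl2, 0 °C) to the C6 enone F2. F2 is reduced 1,2 with an oxazaborolidine (Corey–Bakshi–Shibata) catalyst and catecholborane at −78 °C, the catalyst enantiomer being chosen to deliver hydride to the face that gives the 6R alcohol. The fallback sets out from 25 and comes back at 27.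

**Step 12.** Ring closure onto the 1,1-disubstituted, electron-poor bromomethyl acrylate may be slow, so that catalyst decay or dimerisation through the terminal vinyl group competes, and the allylic bromide may interfere with the ruthenium carbene. Fallback from 20: acylation with acryloyl chloride (i-Pr2NEt, CH2Cl2, −20 °C) gives the acrylate F3. Its metathesis now forms only a disubstituted olefin and gives the butenolide F4. Morita–Baylis–Hillman hydroxymethylation (aqueous formaldehyde, imidazole, THF/H2O) gives the 3-(hydroxymethyl)butenolide F5, and Appel bromination (CBr4, PPh3, CH2Cl2, 0 °C) returns to the route at 23. The weakly basic catalyst is chosen to limit epimerisation at C8.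

**Step 2.** The two primary allylic hydroxyls of 2 may not be discriminated well enough, leading to bis-silylation and the regioisomeric monoether. Fallback from 1: the symmetrical diol is monosilylated first (NaH, then TBSCl, THF) to the monosilyl ether F6. Hydroxyl-directed hydrostannation of F6 (Bu3SnH, Pd or Mo catalysis) places tin on the carbon next to the free hydroxyl and returns to the route at 3.

**Step 4.** The α-(silyloxymethyl)alkenyllithium may undergo β-elimination of silyloxide or oxygen-to-carbon silyl migration faster than it opens the epoxide. Fallback from 4: iododestannylation (I2, CH2Cl2, 0 °C) gives the alkenyl iodide F7. Suzuki–Miyaura coupling with vinylboronic acid pinacol ester (Pd(PPh3)4, K2CO3) gives the diene F8. Hydroboration of the monosubstituted vinyl group with 9-BBN and oxidation (NaBO3) returns to the route at 7.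

**Step 20.** Chemoselectivity may be lost (acylation of 6-OH as well), the nucleophilic catalyst may displace the allylic acetate of the activated acid in an SN2′ process, or the basic medium may start lactone migration to O6. Fallback from 28: Mitsunobu esterification with 34 (PPh3, DIAD, THF, 0 °C) activates the unhindered primary allylic alcohol instead of the acid and gives 35 directly; no new compound is made.

## Further compounds

F1 | step 15 | (3aS,4S,5Z,9E,11aS)-6-{[(tert-butyldiphenylsilyl)oxy]methyl}-4-hydroxy-10-methyl-3-methylidene-3a,4,7,8,11,11a-hexahydrocyclodeca[b]furan-2(3H)-one (C6 epimer of 27) | C=C1C(=O)O[C@H]2C/C(C)=C/CC/C(CO[Si](c3ccccc3)(c3ccccc3)C(C)(C)C)=C/[C@H](O)[C@H]12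
F2 | step 15 | (3aR,5Z,9E,11aS)-6-{[(tert-butyldiphenylsilyl)oxy]methyl}-10-methyl-3-methylidene-3a,7,8,11,11a-pentahydrocyclodeca[b]furan-2,4(3H)-dione (C6 enone) | C=C1C(=O)O[C@H]2C/C(C)=C/CC/C(CO[Si](c3ccccc3)(c3ccccc3)C(C)(C)C)=C/C(=O)[C@H]12
F3 | step 12 | (3S,5E,9Z)-11-[(tert-butyldimethylsilyl)oxy]-9-{[(tert-butyldiphenylsilyl)oxy]methyl}-5-methylundeca-1,5,9-trien-3-yl acrylate | C=C[C@@H](OC(=O)C=C)C/C(C)=C/CC/C(CO[Si](c1ccccc1)(c1ccccc1)C(C)(C)C)=C/CO[Si](C)(C)C(C)(C)C
F4 | step 12 | (S)-5-[(2E,6Z)-8-[(tert-butyldimethylsilyl)oxy]-6-{[(tert-butyldiphenylsilyl)oxy]methyl}-2-methylocta-2,6-dien-1-yl]furan-2(5H)-one | O=C1C=C[C@H](C/C(C)=C/CC/C(CO[Si](c2ccccc2)(c2ccccc2)C(C)(C)C)=C/CO[Si](C)(C)C(C)(C)C)O1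
F5 | step 12 | (S)-5-[(2E,6Z)-8-[(tert-butyldimethylsilyl)oxy]-6-{[(tert-butyldiphenylsilyl)oxy]methyl}-2-methylocta-2,6-dien-1-yl]-3-(hydroxymethyl)furan-2(5H)-one | OCC1=C[C@H](C/C(C)=C/CC/C(CO[Si](c2ccccc2)(c2ccccc2)C(C)(C)C)=C/CO[Si](C)(C)C(C)(C)C)OC1=O
F6 | step 2 | 4-[(tert-butyldimethylsilyl)oxy]but-2-yn-1-ol | CC(C)(C)[Si](C)(C)OCC#CCO
F7 | step 4 | (E)-4-[(tert-butyldimethylsilyl)oxy]-1-[(tert-butyldiphenylsilyl)oxy]-2-iodobut-2-ene | CC(C)(C)[Si](C)(C)OC/C=C(CO[Si](c1ccccc1)(c1ccccc1)C(C)(C)C)/I
F8 | step 4 | (Z)-5-[(tert-butyldimethylsilyl)oxy]-3-{[(tert-butyldiphenylsilyl)oxy]methyl}penta-1,3-diene | C=C/C(CO[Si](c1ccccc1)(c1ccccc1)C(C)(C)C)=C/CO[Si](C)(C)C(C)(C)C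
F0 | step 20 | none | none
A1 | alternative 1 | methyl (2Z,4R,5Z,9E)-2-(bromomethyl)-4-[(tert-butyldimethylsilyl)oxy]-6-{[(tert-butyldiphenylsilyl)oxy]methyl}-10-methyl-12-oxododeca-2,5,9-trienoate | COC(=O)/C(CBr)=C/[C@H](O[Si](C)(C)C(C)(C)C)/C=C(CO[Si](c1ccccc1)(c1ccccc1)C(C)(C)C)/CC/C=C(C)/CC=O
A2 | alternative 1 | (3aR,4R,5Z,9E,11aS)-4-[(tert-butyldimethylsilyl)oxy]-6-{[(tert-butyldiphenylsilyl)oxy]methyl}-10-methyl-3-methylidene-3a,4,7,8,11,11a-hexahydrocyclodeca[b]furan-2(3H)-one | C=C1C(=O)O[C@H]2C/C(C)=C/CC/C(CO[Si](c3ccccc3)(c3ccccc3)C(C)(C)C)=C/[C@@H](O[Si](C)(C)C(C)(C)C)[C@H]12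
A3 | alternative 2 | 13-membered diallyl ether: (S)-configured 1-oxacyclotrideca-3,7,11-triene with OTBS at C8, CH2OTBS at C11, CH2OTBDPS at C4 and methyl at C10 (germacrane numbering, O between C6 and C13) | O1C/C=C(CO[Si](c2ccccc2)(c2ccccc2)C(C)(C)C)/CC/C=C(C)/C[C@H](O[Si](C)(C)C(C)(C)C)/C=C(CO[Si](C)(C)C(C)(C)C)/C1
A4 | alternative 2 | (6R,7S,8S)-8-[(tert-butyldimethylsilyl)oxy]-12-[(tert-butyldimethylsilyl)oxy]-15-[(tert-butyldiphenylsilyl)oxy]germacra-1(10)E,4Z,11(13)-trien-6-ol | C=C(CO[Si](C)(C)C(C)(C)C)[C@@H]1[C@@H](O[Si](C)(C)C(C)(C)C)C/C(C)=C/CC/C(CO[Si](c2ccccc2)(c2ccccc2)C(C)(C)C)=C/[C@H]1O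
A5 | alternative 3 | 3-{[(tert-butyldimethylsilyl)oxy]methyl}-6-(prop-1-en-2-yl)-1-vinylcyclohex-2-en-1-ol, vinyl and isopropenyl trans (one enantiomer drawn) | C=C[C@]1(O)C=C(CO[Si](C)(C)C(C)(C)C)CC[C@H]1C(C)=C
A6 | alternative 3 | (2E,6E)-3-{[(tert-butyldimethylsilyl)oxy]methyl}-7-methylcyclodeca-2,6-dien-1-one (ring-cis C4=C5, germacrane numbering) | O=C1CCC/C(C)=C/CC/C(CO[Si](C)(C)C(C)(C)C)=C\1
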